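All runs are simulated on assumed constants; noise was put on by code.

The target, which substrate and partner make together, is judged by its share in target plus homo product at the end of the four flasks below, and we read the earlier runs first.

| flask | substrate | partner | capture agent | remark | time |
|---|---|---|---|---|---|
| birch | 0.050 M | 0.90 equiv | 0.050 M | run made earlier |  |
| elm | 0.034 M | 0.90 equiv | 0.050 M | run made earlier |  |
| larch | 0.075 M | 0.90 equiv | 0.050 M | run made earlier |  |
| cedar | 0.050 M | 0.90 equiv | 0.10 M | run made earlier |  |
| north | 0.050 M (fed, over 10 d) | 0.900 equiv | 0.0500 M | all else is in the flask from the start; the feed brings no volume worth counting | 15 d |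
| south-west | 0.050 M | 0.900 equiv (fed, over 10 d) | 0.0500 M | all else is in the flask from the start; the feed brings no volume worth counting | 15 d |
| south-east | 0.050 M | 0.900 equiv | 0.0500 M | everything together at the start | 15 d |
| north-west | 0.050 M (in portions, 2, over 10 d) | 0.900 equiv | 0.0500 M | first portion at the start, last at 10 d | 15 d |

| run | time / d | target / % | homo product / % |
|---|---|---|---|
| birch | 0.625 | 5 | 3 |
| birch | 1.25 | 8 | 10 |
| birch | 2.08 | 15 | 15 |
| birch | 3.00 | 11 | 17 |
| birch | 5.00 | 7 | 18 |
| birch | 10.0 | 0 | 19 |
| elm | 0.833 | 5 | 6 |
| elm | 2.50 | 8 | 14 |
| elm | 4.00 | 10 | 16 |
| elm | 6.00 | 5 | 13 |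
| elm | 10.0 | 3 | 16 |
| elm | 12.0 | 1 | 14 |
| larch | 0.833 | 8 | 10 |
| larch | 2.50 | 15 | 20 |
| larch | 4.00 | 10 | 20 |
| larch | 6.00 | 7 | 23 |
| larch | 10.0 | 7 | 23 |
| larch | 12.0 | 6 | 24 |
| cedar | 1.04 | 4 | 4 |
| cedar | 3.00 | 7 | 9 |
| cedar | 6.00 | 1 | 9 |
| cedar | 8.00 | 4 | 13 |
| cedar | 12.0 | 5 | 9 |

(each reading ± 1.5 percentage points)

- which flask leads in share of target in target plus homo product ("all alike" within 1.5 percentage points) (north / south-west / south-east / north-west / all alike)
- share of target in target plus homo product at the end, north
- share of target in target plus homo product at the end, south-west
- share of target in target plus homo product at the end, south-east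
- share of target in target plus homo product at the end, north-west

- in percentages every species weighs as the substrate in it: one homo product counts as two

Which numbers must be known well? In birch at 5.00 d the readings give a share of 28.0%; an error of one scatter in homo product moves it by 1.6 percentage points, but the same error in target moves it by 4.1 points, more than the homo error does, so the small late target matters most among the readings. Partner cannot be tested this way, because birch, elm, larch and cedar each held 0.90 equiv. So we take its number from the charge and carry the partner charge, the concentration of partner a flask has received once its whole charge is in 0.0450 M. This is less than the substrate or the capture agent, so partner is the reagent charged in the smallest amount, and its balance is the one we write. The birch peak reading of target is 16.7% of that charge, below it, so our reckoning takes the charge as a ceiling on target and gives no shares.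

The forecast, which does give shares, named north as leader, with 48% there, 45% in north-west, 12% in south-west and 6% in south-east, holding that “late-made target survives”.

The flasks put north ahead with 39.8%, then north-west 34.3%, south-east 14.4% and south-west 3.60%. South-west thus stands below south-east, where the forecast had south-west above south-east.

    open intermediate + second intermediate → target (k = 0.00790 L mol⁻¹ min⁻¹)
    target ⇌ isomer of the product (K = 9.50, k = 4.90 × 10⁻⁴ min⁻¹)
    substrate → open intermediate (k = 9.50 × 10⁻⁴ min⁻¹)
    open intermediate + capture agent → trapped intermediate (k = 0.00850 L mol⁻¹ min⁻¹)
    2 open intermediate → homo product (k = 0.00500 L mol⁻¹ min⁻¹)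
    substrate + target → side product (k = 9.10 × 10⁻⁴ L mol⁻¹ min⁻¹)
    partner → second intermediate (k = 0.00110 min⁻¹)

In south-west the turnover of substrate to open intermediate has its midpoint at 0.507 d, much earlier than the 5.63 d of partner to second intermediate. The balance shows what stands at the end of south-west: of 0.0450 M, 0.0393 M remains as second intermediate and 0.00570 M has gone on. A neighbour of south-west with 3.60 equiv of partner has a charge of 0.180 M, of which 0.167 M remains as second intermediate and 0.0126 M has gone on; its computed share is 8.75%, from 2.39% target and 25.0% homo product.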